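The quinone ring is dissected into three pieces: the C1 carbonyl (a CO ligand), C2–C3 (a terminal alkyne already carrying the complete (R)-acyloxy side chain) and C4 plus the benzenoid ring (an aryl(methoxy)carbene chromium complex). A Dötz benzannulation joins them in one operation; its final bond-forming event, 6π-electrocyclisation of a chromium-bound arylvinylketene, links C1 to C8a and closes the ring. The step exploits the 1,4-dioxygenated ring whose only substituent (C2) sits beside the CO-derived carbonyl, and the free ortho C–H of the aryl group that becomes C8a. Oxidative work-up delivers the quinone; mild MOM cleavage then unveils the 5,8-dihydroxy pattern.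

Key step: step 7

Assumption: the (S,S)-ProPhenol ligand is taken to deliver the 3R carbinol in step 2 (accepted facial model; the commercial (R,R)-ligand would be used if the sense were opposite), (R)-2-methylbutanoic acid is taken as commercial, and the target is treated as the naphthazarin tautomer drawn, with the side chain on the quinone ring.

**Step 1**
Reactants: 1 2-methylbut-3-en-2-ol; 2 (E)-but-2-enal (crotonaldehyde)
Product: 3 (E)-4-hydroxy-4-methylpent-2-enal
Conditions: Hoveyda–Grubbs II (2.5 mol%), 1 in excess, CH2Cl2, 40 °C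
Reagents that add atoms: none
Why: Olefin cross-metathesis between a hindered tertiary allylic alcohol and an enal, both slow to homodimerise, should give the thermodynamically favoured E-enal with loss of propene.

**Step 2**
Reactants: 3 (E)-4-hydroxy-4-methylpent-2-enal; 4 ethynyltrimethylsilane
Product: 6 (3R,4E)-6-methyl-1-(trimethylsilyl)hept-4-en-1-yne-3,6-diol, via alkynyl(methyl)zinc 5 (not isolated)
Conditions: Me2Zn (4 equiv), (S,S)-ProPhenol (10 mol%), Ph3P=O (20 mol%), toluene, 0 → 4 °C; aq. NH4Cl
Reagents that add atoms: none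
Why: Zn–ProPhenol-catalysed asymmetric alkynylation of an α,β-unsaturated aldehyde, in which the chiral dinuclear zinc catalyst delivers the alkynyl group to one aldehyde face and sets C3 as R, the extra Me2Zn masking the tertiary hydroxyl as its zinc alkoxide.

**Step 3**
Reactants: 6 (3R,4E)-6-methyl-1-(trimethylsilyl)hept-4-en-1-yne-3,6-diol
Product: 7 (3R,4E)-6-methylhept-4-en-1-yne-3,6-diol
Conditions: K2CO3 (0.2 equiv), MeOH, 0 °C → rt
Reagents that add atoms: none
Why: Base-catalysed methanolysis of the C(sp)–Si bond (protodesilylation) frees the terminal alkyne without touching the carbinol stereocentre.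

**Step 4**
Reactants: 7 (3R,4E)-6-methylhept-4-en-1-yne-3,6-diol; 8 (R)-2-methylbutanoic acid
Product: 9 (3R,4E)-6-hydroxy-6-methylhept-4-en-1-yn-3-yl (2R)-2-methylbutanoate
Conditions: DCC (1.1 equiv), DMAP (0.1 equiv), CH2Cl2, 0 °C
Reagents that add atoms: none
Why: Steglich esterification acylates the secondary hydroxyl while the tertiary hydroxyl is inert, and low temperature with catalytic DMAP should leave both stereocentres intact.

**Step 5**
Reactants: 10 hydroquinone
Product: 11 1,4-bis(methoxymethoxy)benzene
Conditions: NaH (2.5 equiv), MOMCl (2.5 equiv), DMF, 0 °C → rt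
Reagents that add atoms: chloromethyl methyl ether, COCCl
Why: Williamson-type O-alkylation of the bis-phenoxide with MOMCl installs two acetal groups that later direct ortho-lithiation and are removable by mild acid.

**Step 6**
Reactants: 11 1,4-bis(methoxymethoxy)benzene; 12 chromium hexacarbonyl
Product: 15 pentacarbonyl{[2,5-bis(methoxymethoxy)phenyl](methoxy)methylidene}chromium(0), via aryllithium 13 (not isolated), via lithium acylchromate 14 (not isolated)
Conditions: n-BuLi (1.05 equiv), TMEDA, Et2O, 0 °C; Cr(CO)6, 0 °C → rt; then Me3OBF4, CH2Cl2, 0 °C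
Reagents that add atoms: trimethyloxonium tetrafluoroborate, C[O+](C)C.F[B-](F)(F)F
Why: Fischer carbene synthesis: MOM-directed ortho-lithiation (all four ring positions are equivalent), addition of the aryllithium to a CO ligand, and O-methylation of the acyl chromate.

**Step 7**
Reactants: 9 (3R,4E)-6-hydroxy-6-methylhept-4-en-1-yn-3-yl (2R)-2-methylbutanoate; 15 pentacarbonyl{[2,5-bis(methoxymethoxy)phenyl](methoxy)methylidene}chromium(0)
Product: 18 (1R,2E)-1-[5,8-bis(methoxymethoxy)-1,4-dioxo-1,4-dihydronaphthalen-2-yl]-4-hydroxy-4-methylpent-2-en-1-yl (2R)-2-methylbutanoate, via naphthol tricarbonylchromium complex 16 (not isolated), via free naphthol 17 (not isolated)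
Conditions: THF (degassed), 50 °C, Ar; then CAN (7 equiv), MeCN/H2O, 0 °C
Reagents that add atoms: water, O
Why: Dötz benzannulation: after thermal loss of one CO from 15 the terminal alkyne of 9 inserts into the Cr=C bond, CO inserts to give a chromium-bound arylvinylketene, and 6π-electrocyclisation onto the aryl ring followed by tautomerisation gives naphthol complex 16, which CAN demetalates (17) and oxidises to the quinone. The closest known reaction type is exactly this benzannulation of aryl(alkoxy)carbene chromium complexes with terminal alkynes followed by oxidative work-up to 1,4-naphthoquinones. The one ring that closes, the six-membered quinone ring, does so by electrocyclic closure of the ketene carbon (future C1) onto the aryl ortho carbon (future C8a), the C3–C4 and C1–C2 bonds having been made by the two insertions. No stereocentre is created, and the carbinol centre and the ester α-centre of 9 are spectators under the neutral thermal conditions. The step needs regioselective alkyne insertion, secured by the steric bias of a terminal alkyne that places its branched substituent next to the CO-derived carbon, and a single site of closure, secured because the other ortho position of the aryl group is blocked by OMOM. Phenol formation over indene or furan products is favoured by an aryl(methoxy)carbene in THF, and CAN should oxidise only the free-naphthol ring, leaving the MOM-protected ring intact.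

**Step 8**
Reactants: 18 (1R,2E)-1-[5,8-bis(methoxymethoxy)-1,4-dioxo-1,4-dihydronaphthalen-2-yl]-4-hydroxy-4-methylpent-2-en-1-yl (2R)-2-methylbutanoate
Product: 19 (1R,2E)-1-(5,8-dihydroxy-1,4-dioxo-1,4-dihydronaphthalen-2-yl)-4-hydroxy-4-methylpent-2-en-1-yl (2R)-2-methylbutanoate
Conditions: 2 M aq. HCl, THF, 0 °C → rt
Reagents that add atoms: none
Why: Acid-catalysed acetal hydrolysis of the two aryl MOM ethers should be fast because each aryloxy oxygen is peri to a quinone carbonyl (a vinylogous carboxylate leaving group), so the ester and the tertiary allylic alcohol should survive the brief mild exposure.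

**Compound list**
1 | 2-methylbut-3-en-2-ol | C=CC(C)(C)O | starting material
2 | (E)-but-2-enal | C/C=C/C=O | starting material
3 | (E)-4-hydroxy-4-methylpent-2-enal | CC(C)(O)/C=C/C=O | intermediate
4 | ethynyltrimethylsilane | C#C[Si](C)(C)C | starting material
5 | methyl[(trimethylsilyl)ethynyl]zinc (not isolated) | C[Zn]C#C[Si](C)(C)C | intermediate
6 | (3R,4E)-6-methyl-1-(trimethylsilyl)hept-4-en-1-yne-3,6-diol | O[C@H](/C=C/C(C)(C)O)C#C[Si](C)(C)C | intermediate
7 | (3R,4E)-6-methylhept-4-en-1-yne-3,6-diol | O[C@H](/C=C/C(C)(C)O)C#C | intermediate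
8 | (R)-2-methylbutanoic acid | CC[C@@H](C)C(=O)O | starting material
9 | (3R,4E)-6-hydroxy-6-methylhept-4-en-1-yn-3-yl (2R)-2-methylbutanoate | CC[C@@H](C)C(=O)O[C@H](/C=C/C(C)(C)O)C#C | intermediate
10 | hydroquinone | Oc1ccc(O)cc1 | starting material
11 | 1,4-bis(methoxymethoxy)benzene | COCOc1ccc(OCOC)cc1 | intermediate
12 | chromium hexacarbonyl | O=C=[Cr](=C=O)(=C=O)(=C=O)(=C=O)=C=O | starting material
13 | [2,5-bis(methoxymethoxy)phenyl]lithium (not isolated) | [Li]c1cc(OCOC)ccc1OCOC | intermediate
14 | lithium pentacarbonyl{[2,5-bis(methoxymethoxy)phenyl](oxido)methylidene}chromate (not isolated) | [Li+].[O-]C(c1cc(OCOC)ccc1OCOC)=[Cr](=C=O)(=C=O)(=C=O)(=C=O)=C=O | intermediate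
15 | pentacarbonyl{[2,5-bis(methoxymethoxy)phenyl](methoxy)methylidene}chromium(0) | COC(c1cc(OCOC)ccc1OCOC)=[Cr](=C=O)(=C=O)(=C=O)(=C=O)=C=O | intermediate
16 | tricarbonylchromium η6-complex of naphthol 17, Cr(CO)3 on the new ring, written as arene plus Cr(CO)3 fragment (not isolated) | CC[C@@H](C)C(=O)O[C@H](/C=C/C(C)(C)O)c1cc(OC)c2c(OCOC)ccc(OCOC)c2c1O.O=C=[Cr](=C=O)=C=O | intermediate
17 | (1R,2E)-4-hydroxy-1-[1-hydroxy-4-methoxy-5,8-bis(methoxymethoxy)naphthalen-2-yl]-4-methylpent-2-en-1-yl (2R)-2-methylbutanoate (not isolated) | CC[C@@H](C)C(=O)O[C@H](/C=C/C(C)(C)O)c1cc(OC)c2c(OCOC)ccc(OCOC)c2c1O | intermediate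
18 | (1R,2E)-1-[5,8-bis(methoxymethoxy)-1,4-dioxo-1,4-dihydronaphthalen-2-yl]-4-hydroxy-4-methylpent-2-en-1-yl (2R)-2-methylbutanoate | CC[C@@H](C)C(=O)O[C@H](/C=C/C(C)(C)O)C1=CC(=O)c2c(OCOC)ccc(OCOC)c2C1=O | intermediate
19 | (1R,2E)-1-(5,8-dihydroxy-1,4-dioxo-1,4-dihydronaphthalen-2-yl)-4-hydroxy-4-methylpent-2-en-1-yl (2R)-2-methylbutanoate | CC[C@@H](C)C(=O)O[C@H](/C=C/C(C)(C)O)C1=CC(=O)c2c(O)ccc(O)c2C1=O | target

**Step count**
Total steps: 8. Longest linear sequence: 6 (steps 1, 2, 3, 4, 7, 8); the arene branch (steps 5, 6) joins at step 7.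

**Steps most likely to fail**

Step 7. The nascent ortho-hydroxybenzylic ester may expel its carboxylate (quinone-methide formation) before oxidation, or the vinylcarbene may be diverted before CO insertion. The fallback carries the carbinol as a silyl ether through the benzannulation and esterifies once the quinone exists. It sets out from 7 and comes back at 18. Diol 7 is silylated at the secondary hydroxyl only (TBSCl, imidazole, DMF, 0 °C) to give (3E,5R)-5-[(tert-butyldimethylsilyl)oxy]-2-methylhept-3-en-6-yn-2-ol F1. Benzannulation of F1 with 15 and CAN work-up as in step 7 should give 2-[(1R,2E)-1-[(tert-butyldimethylsilyl)oxy]-4-hydroxy-4-methylpent-2-en-1-yl]-5,8-bis(methoxymethoxy)naphthalene-1,4-dione F2. HF·pyridine in THF/pyridine at 0 °C should free 2-[(1R,2E)-1,4-dihydroxy-4-methylpent-2-en-1-yl]-5,8-bis(methoxymethoxy)naphthalene-1,4-dione F3. Steglich esterification of F3 with 8 (DCC, catalytic DMAP, CH2Cl2, 0 °C) then gives 18.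

Step 8. Ionisation of the tertiary allylic alcohol, or acid-promoted loss of the acyloxy group, may compete with acetal hydrolysis. The fallback replaces the acetal protection by silyl ethers that are released with buffered fluoride. It sets out from 9 and comes back at 19, and uses commercial 2-bromobenzene-1,4-diol as an additional starting material. Silylation (TIPSCl, imidazole, DMF) gives 2-bromo-1,4-bis[(triisopropylsilyl)oxy]benzene F4; the bulky silyl groups are chosen to suppress O-to-C silyl migration in the aryllithium. Bromine–lithium exchange (t-BuLi, Et2O, −78 °C), addition to 12 and O-methylation with Me3OBF4 should give pentacarbonyl{[2,5-bis(triisopropylsilyloxy)phenyl](methoxy)methylidene}chromium(0) F5. Benzannulation of F5 with 9 and CAN work-up should give (1R,2E)-1-[1,4-dioxo-5,8-bis(triisopropylsilyloxy)-1,4-dihydronaphthalen-2-yl]-4-hydroxy-4-methylpent-2-en-1-yl (2R)-2-methylbutanoate F6. TBAF buffered with AcOH in THF at 0 °C then gives 19 without any acid step.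

Step 2. The zinc alkoxide of the free tertiary hydroxyl may inhibit the catalyst, methyl transfer may compete, and facial selectivity may be poor. The fallback sets the stereocentre by reagent-controlled reduction of a ketone instead. It sets out from 3 and 4 and comes back at 6. Addition of lithium (trimethylsilyl)acetylide (from 4 and n-BuLi, excess, THF, −78 °C) to 3 gives racemic (4E)-6-methyl-1-(trimethylsilyl)hept-4-en-1-yne-3,6-diol F7. MnO2 in CH2Cl2 oxidises the doubly activated carbinol to (4E)-6-hydroxy-6-methyl-1-(trimethylsilyl)hept-4-en-1-yn-3-one F8. Midland reduction with (R)-Alpine-Borane (THF, rt), which treats the alkyne as the small group, should give the 3R alcohol 6.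

**Further compounds**
F1 | step 7 | (3E,5R)-5-[(tert-butyldimethylsilyl)oxy]-2-methylhept-3-en-6-yn-2-ol | CC(C)(C)[Si](C)(C)O[C@H](/C=C/C(C)(C)O)C#C
F2 | step 7 | 2-[(1R,2E)-1-[(tert-butyldimethylsilyl)oxy]-4-hydroxy-4-methylpent-2-en-1-yl]-5,8-bis(methoxymethoxy)naphthalene-1,4-dione | CC(C)(C)[Si](C)(C)O[C@H](/C=C/C(C)(C)O)C1=CC(=O)c2c(OCOC)ccc(OCOC)c2C1=O
F3 | step 7 | 2-[(1R,2E)-1,4-dihydroxy-4-methylpent-2-en-1-yl]-5,8-bis(methoxymethoxy)naphthalene-1,4-dione | O[C@H](/C=C/C(C)(C)O)C1=CC(=O)c2c(OCOC)ccc(OCOC)c2C1=O
F4 | step 8 | 2-bromo-1,4-bis[(triisopropylsilyl)oxy]benzene | CC(C)[Si](Oc1ccc(O[Si](C(C)C)(C(C)C)C(C)C)c(Br)c1)(C(C)C)C(C)C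
F5 | step 8 | pentacarbonyl{[2,5-bis(triisopropylsilyloxy)phenyl](methoxy)methylidene}chromium(0) | COC(c1cc(O[Si](C(C)C)(C(C)C)C(C)C)ccc1O[Si](C(C)C)(C(C)C)C(C)C)=[Cr](=C=O)(=C=O)(=C=O)(=C=O)=C=O
F6 | step 8 | (1R,2E)-1-[1,4-dioxo-5,8-bis(triisopropylsilyloxy)-1,4-dihydronaphthalen-2-yl]-4-hydroxy-4-methylpent-2-en-1-yl (2R)-2-methylbutanoate | CC[C@@H](C)C(=O)O[C@H](/C=C/C(C)(C)O)C1=CC(=O)c2c(O[Si](C(C)C)(C(C)C)C(C)C)ccc(O[Si](C(C)C)(C(C)C)C(C)C)c2C1=O
F7 | step 2 | racemic (4E)-6-methyl-1-(trimethylsilyl)hept-4-en-1-yne-3,6-diol | OC(/C=C/C(C)(C)O)C#C[Si](C)(C)C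
F8 | step 2 | (4E)-6-hydroxy-6-methyl-1-(trimethylsilyl)hept-4-en-1-yn-3-one | O=C(/C=C/C(C)(C)O)C#C[Si](C)(C)C
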